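The 17-membered ring (N1 amide nitrogen, C2 carbonyl, C3, C4 nonyl-bearing stereocentre, N5, C6–C8, N9, C10–C13, N14, C15–C17) is opened at C11–C12, the central bond of the four-carbon bridge between N9 and N14, which is remote from C4 and has an allylic N–CH2 group on each side. Ring-closing metathesis of an open-chain (R)-diene bearing N-allyl groups on N9 and N14 forms this bond and the macrocycle in one operation. N5, N9 and N14 are all benzyl carbamates, so one hydrogenation then saturates C11=C12 and unmasks the three amines. C4 is set by asymmetric reductive amination of methyl 3-oxododecanoate.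

Key step: step 8

Remark: the ring numbering above is used throughout; Cbz = benzyloxycarbonyl; (R)-dm-segphos = (R)-5,5'-bis[bis(3,5-dimethylphenyl)phosphino]-4,4'-bi-1,3-benzodioxole. The C11=C12 geometry of 15 is assumed to be immaterial (E is drawn), because step 9 removes it.

Step 1
Reactants: 1 methyl 3-oxododecanoate
Product: 3 methyl (3R)-3-aminododecanoate, via methyl (2Z)-3-aminododec-2-enoate 2 (not isolated)
Conditions: NH4OAc (5 equiv), Ru(OAc)2((R)-dm-segphos) (1 mol%), H2 (30 bar), MeOH, 80 °C; aq NaHCO3 work-up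
Reagents that add atoms: ammonium acetate, CC(=O)[O-].[NH4+]
Why: Direct asymmetric reductive amination, in which 1 condenses with ammonia to the chelating Z-enamino ester 2 and the chiral ruthenium bisphosphine complex hydrogenates one face of it; the (R)-ligand is chosen to give R at C4 by analogy with other β-keto esters and amides that carry a CH2 group on the ketone carbon, and the sense should be confirmed on the first batch by chiral HPLC against the racemate.

Step 2
Reactants: 4 3-bromopropan-1-ol; 5 allylamine
Product: 7 benzyl allyl(3-hydroxypropyl)carbamate, via 3-(allylamino)propan-1-ol 6 (not isolated)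
Conditions: 5 (6 equiv), EtOH, 0 to 50 °C; volatiles removed; then CbzCl (1.1 equiv), Na2CO3, THF/H2O, 0 °C to rt
Reagents that add atoms: benzyl chloroformate, O=C(Cl)OCc1ccccc1
Why: SN2 amination of the primary bromide, with the excess of 5 suppressing dialkylation, followed by Schotten–Baumann N-acylation in which the secondary amine outcompetes the primary alcohol.

Step 3
Reactants: 7 benzyl allyl(3-hydroxypropyl)carbamate
Product: 8 benzyl allyl(3-oxopropyl)carbamate
Conditions: TEMPO (10 mol%), PhI(OAc)2 (1.1 equiv), CH2Cl2, rt; used at once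
Reagents that add atoms: none
Why: Oxoammonium-mediated (TEMPO/PhI(OAc)2) oxidation of the primary alcohol should stop at the aldehyde under anhydrous, base-free conditions, which avoids β-elimination of the carbamate and leaves the allyl group alone.

Step 4
Reactants: 7 benzyl allyl(3-hydroxypropyl)carbamate
Product: 10 benzyl allyl(3-aminopropyl)carbamate, via benzyl allyl(3-azidopropyl)carbamate 9 (not isolated)
Conditions: PPh3, DIAD, (PhO)2P(O)N3, THF, 0 °C to rt; then PPh3, rt; then H2O, 50 °C; acid–base extraction
Reagents that add atoms: diphenylphosphoryl azide, [N-]=[N+]=NP(=O)(Oc1ccccc1)Oc1ccccc1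
Why: Mitsunobu azidation of the primary alcohol followed by Staudinger reduction, a phosphine-based reduction that spares the allyl group and the benzyl carbamate, which catalytic hydrogenation would not.

Step 5
Reactants: 3 methyl (3R)-3-aminododecanoate; 8 benzyl allyl(3-oxopropyl)carbamate
Product: 12 methyl (3R)-3-[{3-[allyl(benzyloxycarbonyl)amino]propyl}(benzyloxycarbonyl)amino]dodecanoate, via N5-monoalkylated amino ester 11 (not isolated)
Conditions: NaBH(OAc)3 (1.4 equiv), AcOH (1 equiv), ClCH2CH2Cl, rt; then aq Na2CO3, CbzCl (1.2 equiv), 0 °C to rt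
Reagents that add atoms: benzyl chloroformate, O=C(Cl)OCc1ccccc1
Why: Reductive amination (iminium reduction by NaBH(OAc)3) of the α-branched primary amine should stop at mono-alkylation, Schotten–Baumann acylation then caps N5, and C4 takes no part, so its R configuration is retained.

Step 6
Reactants: 12 methyl (3R)-3-[{3-[allyl(benzyloxycarbonyl)amino]propyl}(benzyloxycarbonyl)amino]dodecanoate
Product: 13 (3R)-3-[{3-[allyl(benzyloxycarbonyl)amino]propyl}(benzyloxycarbonyl)amino]dodecanoic acid
Conditions: LiOH·H2O (3 equiv), THF/MeOH/H2O, 0 °C to rt; then 1 M HCl to pH 3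
Reagents that add atoms: lithium hydroxide, [Li+].[OH-]
Why: Saponification of the methyl ester by acyl substitution; the N,N-disubstituted benzyl carbamates resist hydroxide at room temperature, and a carbamate nitrogen at C4 is too poor a leaving group for E1cB loss.

Step 7
Reactants: 13 (3R)-3-[{3-[allyl(benzyloxycarbonyl)amino]propyl}(benzyloxycarbonyl)amino]dodecanoic acid; 10 benzyl allyl(3-aminopropyl)carbamate
Product: 14 benzyl allyl{3-[(3R)-3-[{3-[allyl(benzyloxycarbonyl)amino]propyl}(benzyloxycarbonyl)amino]dodecanamido]propyl}carbamate (open-chain (R)-diene; N5, N9, N14 as benzyl carbamates; N-allyl on N9 and N14)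
Conditions: EDC·HCl, HOBt, N-methylmorpholine, CH2Cl2, 0 °C to rt
Reagents that add atoms: none
Why: Carbodiimide/HOBt amide coupling of the primary amine of 10 with the active ester of 13, an acid without an α-stereocentre and therefore without an epimerisation pathway.

Step 8
Reactants: 14 open-chain (R)-diene
Product: 15 tribenzyl (4R,11E)-4-nonyl-2-oxo-1,5,9,14-tetraazacycloheptadec-11-ene-5,9,14-tricarboxylate (E drawn; the Z isomer serves equally)
Conditions: RuCl2(H2IMes)(PCy3)(=CHPh) (second-generation Grubbs catalyst, 2 × 5 mol%), 1,4-benzoquinone (10 mol%), CH2Cl2 (2 mM, 14 added slowly), 40 °C, argon sparge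
Reagents that add atoms: none
Why: After loss of PCy3 the ruthenium benzylidene exchanges with one terminal N-allyl olefin through a ruthenacyclobutane, and the chain-bound alkylidene so formed reacts with the second N-allyl olefin of the same molecule through a second ruthenacyclobutane, which collapses to C11=C12 and a ruthenium methylidene while ethene escapes. The closest known reaction type is macrocyclic ring-closing olefin metathesis of carbamate-protected N,N'-diallyl diamines and polyamines to cyclic but-2-ene-1,4-diamine derivatives. The only ring formed is the 17-membered macrocycle, closed by joining the two terminal olefin carbons of an α,ω-diene so that the new double bond is endocyclic. No stereocentre is created, the olefin geometry is erased in step 9, and C4 lies at least seven bonds from either reacting carbon and cannot epimerise. The selectivity needed is ring closure over chain-growth metathesis and over allyl-to-propenyl isomerisation: 2 mM concentration and sparging out ethene favour the ring, linear oligomers can still back-bite to 15 because each metathesis event is reversible, and 1,4-benzoquinone intercepts the ruthenium hydrides that cause isomerisation. None of the four nitrogens can ligate ruthenium, since N1 is a secondary amide and N5, N9 and N14 are carbamates.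

Step 9
Reactants: 15 tribenzyl (4R,11E)-4-nonyl-2-oxo-1,5,9,14-tetraazacycloheptadec-11-ene-5,9,14-tricarboxylate
Product: 16 (4R)-4-nonyl-1,5,9,14-tetraazacycloheptadecan-2-one
Conditions: H2 (1 atm), 10% Pd/C, CF3CH2OH, rt
Reagents that add atoms: none
Why: Heterogeneous catalytic hydrogenation should saturate C11=C12 whatever its geometry and hydrogenolyse the three benzyl carbamates in the same operation, in a solvent that does not N-alkylate the freed amines; no bond to C4 is touched, so the R configuration carries into 16.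

Compound list
1 | methyl 3-oxododecanoate | CCCCCCCCCC(=O)CC(=O)OC | starting material
2 | methyl (2Z)-3-aminododec-2-enoate | CCCCCCCCC/C(N)=C/C(=O)OC | intermediate (not isolated)
3 | methyl (3R)-3-aminododecanoate | CCCCCCCCC[C@@H](N)CC(=O)OC | intermediate
4 | 3-bromopropan-1-ol | OCCCBr | starting material
5 | allylamine (prop-2-en-1-amine) | C=CCN | starting material
6 | 3-(allylamino)propan-1-ol | OCCCNCC=C | intermediate (not isolated)
7 | benzyl allyl(3-hydroxypropyl)carbamate | OCCCN(CC=C)C(=O)OCc1ccccc1 | intermediate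
8 | benzyl allyl(3-oxopropyl)carbamate | O=CCCN(CC=C)C(=O)OCc1ccccc1 | intermediate
9 | benzyl allyl(3-azidopropyl)carbamate | [N-]=[N+]=NCCCN(CC=C)C(=O)OCc1ccccc1 | intermediate (not isolated)
10 | benzyl allyl(3-aminopropyl)carbamate | NCCCN(CC=C)C(=O)OCc1ccccc1 | intermediate
11 | methyl (3R)-3-({3-[allyl(benzyloxycarbonyl)amino]propyl}amino)dodecanoate | CCCCCCCCC[C@@H](NCCCN(CC=C)C(=O)OCc1ccccc1)CC(=O)OC | intermediate (not isolated)
12 | methyl (3R)-3-[{3-[allyl(benzyloxycarbonyl)amino]propyl}(benzyloxycarbonyl)amino]dodecanoate | CCCCCCCCC[C@@H](N(CCCN(CC=C)C(=O)OCc1ccccc1)C(=O)OCc1ccccc1)CC(=O)OC | intermediate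
13 | (3R)-3-[{3-[allyl(benzyloxycarbonyl)amino]propyl}(benzyloxycarbonyl)amino]dodecanoic acid | CCCCCCCCC[C@@H](N(CCCN(CC=C)C(=O)OCc1ccccc1)C(=O)OCc1ccccc1)CC(=O)O | intermediate
14 | benzyl allyl{3-[(3R)-3-[{3-[allyl(benzyloxycarbonyl)amino]propyl}(benzyloxycarbonyl)amino]dodecanamido]propyl}carbamate (open-chain diene) | CCCCCCCCC[C@@H](N(CCCN(CC=C)C(=O)OCc1ccccc1)C(=O)OCc1ccccc1)CC(=O)NCCCN(CC=C)C(=O)OCc1ccccc1 | intermediate
15 | tribenzyl (4R,11E)-4-nonyl-2-oxo-1,5,9,14-tetraazacycloheptadec-11-ene-5,9,14-tricarboxylate | CCCCCCCCC[C@@H]1CC(=O)NCCCN(C(=O)OCc2ccccc2)C/C=C/CN(C(=O)OCc2ccccc2)CCCN1C(=O)OCc1ccccc1 | intermediate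
16 | (4R)-4-nonyl-1,5,9,14-tetraazacycloheptadecan-2-one | CCCCCCCCC[C@@H]1CC(=O)NCCCNCCCCNCCCN1 | target

Total step count: 9.
Longest linear sequence: 7 steps (steps 2, 3, 5, 6, 7, 8, 9, from 4 and 5); the branch from 1 takes 6 steps.

Steps most likely to fail

Step 8. The ring closure may lose to chain-growth metathesis, the N-allyl double bonds may migrate to enamides and give a contracted ring, or the catalyst may stall through chelation by the carbamate carbonyl groups. The fallback closes the same ring through the two C–N bonds N9–C10 and C13–N14 (Richman–Atkins-type bis-N-alkylation of sulfonamides) instead of through C11=C12. It sets out from 3 and comes back to the route at 16. Reductive amination of 3 with commercial tert-butyl (3-oxopropyl)carbamate (NaBH(OAc)3) would give methyl (3R)-3-({3-[(tert-butoxycarbonyl)amino]propyl}amino)dodecanoate F1. Sulfonylation of N5 with 2-nitrobenzenesulfonyl chloride (Et3N, DMAP) would give methyl (3R)-3-[{3-[(tert-butoxycarbonyl)amino]propyl}(2-nitrophenylsulfonyl)amino]dodecanoate F2. Saponification with LiOH would give (3R)-3-[{3-[(tert-butoxycarbonyl)amino]propyl}(2-nitrophenylsulfonyl)amino]dodecanoic acid F3. EDC/HOBt coupling with commercial tert-butyl (3-aminopropyl)carbamate would give tert-butyl {3-[(3R)-3-[{3-[(tert-butoxycarbonyl)amino]propyl}(2-nitrophenylsulfonyl)amino]dodecanamido]propyl}carbamate F4. HCl in dioxane would remove both Boc groups to give (3R)-N-(3-aminopropyl)-3-[(3-aminopropyl)(2-nitrophenylsulfonyl)amino]dodecanamide F5. Sulfonylation of both primary amines would give (3R)-3-[{3-[(2-nitrophenylsulfonyl)amino]propyl}(2-nitrophenylsulfonyl)amino]-N-{3-[(2-nitrophenylsulfonyl)amino]propyl}dodecanamide F6. Slow addition of F6 and 1,4-dibromobutane to Cs2CO3 in DMF at 60 °C would give (4R)-4-nonyl-5,9,14-tris[(2-nitrophenyl)sulfonyl]-1,5,9,14-tetraazacycloheptadecan-2-one F7. PhSH/K2CO3 in DMF would then remove the three sulfonyl groups and give 16.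

Step 1. The enantioselectivity may be insufficient, or hydrogenation of the ketone to the β-hydroxy ester and ammonolysis of the ester may compete. The fallback sets the configuration at oxygen and inverts it with nitrogen; it sets out from 1 and comes back at 3. Noyori hydrogenation of 1 with RuCl2((S)-binap), H2, MeOH would give methyl (3S)-3-hydroxydodecanoate F8. Mitsunobu azidation (PPh3, DIAD, (PhO)2P(O)N3, THF, 0 °C) with inversion would give methyl (3R)-3-azidododecanoate F9. Staudinger reduction (PPh3, THF/H2O) would give 3.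

Step 5. The primary amine may be alkylated twice, or aldehyde 8 may undergo β-elimination or self-condensation before it is trapped. The fallback replaces reductive amination by sulfonamide activation (Fukuyama sequence); it sets out from 3 and comes back at 11. 2-Nitrobenzenesulfonyl chloride/Et3N would give methyl (3R)-3-{[(2-nitrophenyl)sulfonyl]amino}dodecanoate F10. Fukuyama–Mitsunobu alkylation with alcohol 7 (PPh3, DIAD, THF) would give methyl (3R)-3-[{3-[allyl(benzyloxycarbonyl)amino]propyl}(2-nitrophenylsulfonyl)amino]dodecanoate F11. PhSH/K2CO3 would give 11, which is acylated with benzyl chloroformate as in the second stage of step 5 to give 12.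

Further compounds
F1 | step 8 | methyl (3R)-3-({3-[(tert-butoxycarbonyl)amino]propyl}amino)dodecanoate | CCCCCCCCC[C@@H](NCCCNC(=O)OC(C)(C)C)CC(=O)OC
F2 | step 8 | methyl (3R)-3-[{3-[(tert-butoxycarbonyl)amino]propyl}(2-nitrophenylsulfonyl)amino]dodecanoate | CCCCCCCCC[C@@H](N(CCCNC(=O)OC(C)(C)C)S(=O)(=O)c1ccccc1[N+](=O)[O-])CC(=O)OC
F3 | step 8 | (3R)-3-[{3-[(tert-butoxycarbonyl)amino]propyl}(2-nitrophenylsulfonyl)amino]dodecanoic acid | CCCCCCCCC[C@@H](N(CCCNC(=O)OC(C)(C)C)S(=O)(=O)c1ccccc1[N+](=O)[O-])CC(=O)O
F4 | step 8 | tert-butyl {3-[(3R)-3-[{3-[(tert-butoxycarbonyl)amino]propyl}(2-nitrophenylsulfonyl)amino]dodecanamido]propyl}carbamate | CCCCCCCCC[C@@H](N(CCCNC(=O)OC(C)(C)C)S(=O)(=O)c1ccccc1[N+](=O)[O-])CC(=O)NCCCNC(=O)OC(C)(C)C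
F5 | step 8 | (3R)-N-(3-aminopropyl)-3-[(3-aminopropyl)(2-nitrophenylsulfonyl)amino]dodecanamide | CCCCCCCCC[C@@H](N(CCCN)S(=O)(=O)c1ccccc1[N+](=O)[O-])CC(=O)NCCCN
F6 | step 8 | (3R)-3-[{3-[(2-nitrophenylsulfonyl)amino]propyl}(2-nitrophenylsulfonyl)amino]-N-{3-[(2-nitrophenylsulfonyl)amino]propyl}dodecanamide | CCCCCCCCC[C@@H](N(CCCNS(=O)(=O)c1ccccc1[N+](=O)[O-])S(=O)(=O)c1ccccc1[N+](=O)[O-])CC(=O)NCCCNS(=O)(=O)c1ccccc1[N+](=O)[O-]
F7 | step 8 | (4R)-4-nonyl-5,9,14-tris[(2-nitrophenyl)sulfonyl]-1,5,9,14-tetraazacycloheptadecan-2-one | CCCCCCCCC[C@@H]1CC(=O)NCCCN(S(=O)(=O)c2ccccc2[N+](=O)[O-])CCCCN(S(=O)(=O)c2ccccc2[N+](=O)[O-])CCCN1S(=O)(=O)c1ccccc1[N+](=O)[O-]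
F8 | step 1 | methyl (3S)-3-hydroxydodecanoate | CCCCCCCCC[C@H](O)CC(=O)OC
F9 | step 1 | methyl (3R)-3-azidododecanoate | CCCCCCCCC[C@@H](N=[N+]=[N-])CC(=O)OC
F10 | step 5 | methyl (3R)-3-{[(2-nitrophenyl)sulfonyl]amino}dodecanoate | CCCCCCCCC[C@@H](NS(=O)(=O)c1ccccc1[N+](=O)[O-])CC(=O)OC
F11 | step 5 | methyl (3R)-3-[{3-[allyl(benzyloxycarbonyl)amino]propyl}(2-nitrophenylsulfonyl)amino]dodecanoate | CCCCCCCCC[C@@H](N(CCCN(CC=C)C(=O)OCc1ccccc1)S(=O)(=O)c1ccccc1[N+](=O)[O-])CC(=O)OC
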